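**Assumptions:** CIP analysis of the given SMILES gives (R) at the carbinol (OH > aryl > CH2 > H) and (E) at the alkene. Compounds 1, 2, 6 and 7 are taken as catalogue chemicals.

## Retrosynthetic overview

1. The only ring formed is the 22-membered macrocycle. It is closed last by an intramolecular B-alkyl Suzuki–Miyaura coupling at the ring-A benzylic carbon (C14–aryl), not by RCM at C8=C9 and not by macro-etherification.
2. The seco-compound comes from a bromo-aldehyde and a dialkylzinc. A catalytic asymmetric alkylzinc addition forms C1–C2 and the (R)-carbinol in one step.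
3. The bromo-aldehyde (both benzene rings, bought) comes from syringaldehyde and an arylboronic acid by Chan–Lam etherification, followed by a Me→TIPS swap so the final deprotection needs only fluoride.
4. The C13 chain comes from oct-7-yn-1-ol and 5-bromopent-1-ene. The (E)-alkene is fixed before cyclisation by Na/NH3 reduction of the alkyne.
5. Order: diaryl ether first, stereocenter second, macrocycle last.

## Route

**Step 1**
Reactants: 1 oct-7-yn-1-ol; 2 5-bromopent-1-ene
Product: 3 tridec-12-en-7-yn-1-ol
Conditions: n-BuLi (2.2 equiv), THF/HMPA (or DMPU), −78 → 0 °C; then 2, → rt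
Reagents that add atoms: none
Why: Dianion (alkoxide/acetylide) alkylation; the lithium acetylide is far more nucleophilic than the lithium alkoxide toward a primary bromide, so C-alkylation occurs without a protecting group.

**Step 2**
Reactants: 3
Product: 4 (7E)-trideca-7,12-dien-1-ol
Conditions: Na, NH3(l)/THF, −33 °C; NH4Cl
Reagents that add atoms: none
Why: Dissolving-metal alkyne reduction goes through the trans vinyl radical anion and gives the (E)-alkene essentially exclusively; the isolated terminal alkene and the alkoxide are inert.

**Step 3**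
Reactants: 4
Product: 5 (6E)-13-iodotrideca-1,6-diene
Conditions: I2, PPh3, imidazole, CH2Cl2, 0 °C → rt
Reagents that add atoms: iodine, II
Why: Appel-type iodination, SN2 at the primary carbinol; the alkenes are untouched.

**Step 4**
Reactants: 6 syringaldehyde (4-hydroxy-3,5-dimethoxybenzaldehyde); 7 (3-bromo-5-methoxyphenyl)boronic acid (2 equiv)
Product: 8 4-(3-bromo-5-methoxyphenoxy)-3,5-dimethoxybenzaldehyde
Conditions: Cu(OAc)2, pyridine, 4 Å MS, CH2Cl2, air, rt
Reagents that add atoms: none
Why: Chan–Lam–Evans oxidative Cu(II) O-arylation runs at room temperature, tolerates di-ortho-substituted phenols, and leaves the ArBr and CHO groups untouched.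

**Step 5**
Reactants: 8
Product: 9 4-(3-bromo-5-hydroxyphenoxy)-3,5-dihydroxybenzaldehyde
Conditions: BBr3 (6 equiv), CH2Cl2, −78 °C → rt; H2O
Reagents that add atoms: none
Why: Lewis-acid demethylation of the three aryl methyl ethers; the diaryl ether and ArBr are inert, and the aldehyde is regenerated on aqueous work-up. It is done here because no acid-sensitive benzylic alcohol or alkene is present yet.

**Step 6**
Reactants: 9
Product: 10 4-{3-bromo-5-[(triisopropylsilyl)oxy]phenoxy}-3,5-bis[(triisopropylsilyl)oxy]benzaldehyde
Conditions: TIPSOTf (3.6 equiv), 2,6-lutidine, CH2Cl2, 0 °C → rt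
Reagents that add atoms: TIPSOTf, CC(C)[Si](OS(=O)(=O)C(F)(F)F)(C(C)C)C(C)C
Why: Phenol silylation; aryl TIPS ethers survive organozinc/Ti and hydroboration conditions and are later removed by fluoride without touching the benzylic alcohol or the alkene.

**Step 7**
Reactants: 5 (about 3 equiv); 10
Product: 11 (1R,8E)-1-(4-{3-bromo-5-[(triisopropylsilyl)oxy]phenoxy}-3,5-bis[(triisopropylsilyl)oxy]phenyl)tetradeca-8,13-dien-1-ol
Conditions: 5, Et2Zn (neat), CuI (cat.), 50 °C, then strip volatiles (gives R2Zn in situ); Ti(OiPr)4, (1S,2S)-1,2-bis(trifluoromethanesulfonamido)cyclohexane (8 mol %), PhMe, −20 °C; add 10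
Reagents that add atoms: none
Why: Knochel-type I/Zn exchange followed by Ti–bis(sulfonamide)-catalysed asymmetric dialkylzinc addition to an aromatic aldehyde. The (S,S)-ligand (the enantiomer that gives (R)-1-phenylpropanol from PhCHO/Et2Zn) delivers the alkyl group to the Re face and sets the (R)-carbinol; the ArBr and silyl ethers are inert.

**Step 8**
Reactants: 11
Product: 12 tris-O-TIPS derivative of the target (22-membered diaryl-ether cyclophane; (R)-carbinol, (E)-alkene)
Conditions: 9-BBN (2.5 equiv), THF, rt; then syringe-pump into Pd(OAc)2 (10 mol %), SPhos (20 mol %), K3PO4·H2O (3 equiv), THF, 65 °C, about 2 mM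
Reagents that add atoms: none
Why: Intramolecular B-alkyl Suzuki–Miyaura macrocyclisation. 9-BBN hydroborates only the monosubstituted alkene (anti-Markovnikov; the extra equivalent is consumed by the free OH), and the primary alkylborane couples with the ring-A bromide under high dilution; the (E)-alkene and the stereocenter are not involved. Any partial loss of TIPS here converges in step 9.

**Step 9**
Reactants: 12
Product: 13 target
Conditions: TBAF (3.5 equiv), AcOH (3.5 equiv), THF, 0 °C, degassed
Reagents that add atoms: none
Why: Fluoride desilylation of the three aryl silyl ethers under buffered, non-acidic conditions; the phenoxides are meta to the carbinol, so no quinone methide can form and the (R)-centre is not scrambled.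

## Compound list

1 | oct-7-yn-1-ol | OCCCCCCC#C | starting material
2 | 5-bromopent-1-ene | C=CCCCBr | starting material
3 | tridec-12-en-7-yn-1-ol | OCCCCCCC#CCCCC=C | intermediate
4 | (7E)-trideca-7,12-dien-1-ol | OCCCCCC/C=C/CCCC=C | intermediate
5 | (6E)-13-iodotrideca-1,6-diene | ICCCCCC/C=C/CCCC=C | intermediate
6 | syringaldehyde | COc1cc(C=O)cc(OC)c1O | starting material
7 | (3-bromo-5-methoxyphenyl)boronic acid | COc1cc(Br)cc(c1)B(O)O | starting material
8 | 4-(3-bromo-5-methoxyphenoxy)-3,5-dimethoxybenzaldehyde | COc1cc(Br)cc(c1)Oc1c(OC)cc(C=O)cc1OC | intermediate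
9 | 4-(3-bromo-5-hydroxyphenoxy)-3,5-dihydroxybenzaldehyde | Oc1cc(Br)cc(c1)Oc1c(O)cc(C=O)cc1O | intermediate
10 | tris-TIPS ether of 9 | CC(C)[Si](C(C)C)(C(C)C)Oc1cc(Br)cc(c1)Oc1c(O[Si](C(C)C)(C(C)C)C(C)C)cc(C=O)cc1O[Si](C(C)C)(C(C)C)C(C)C | intermediate
11 | (1R,8E)-seco dienol | CC(C)[Si](C(C)C)(C(C)C)Oc1cc(Br)cc(c1)Oc1c(O[Si](C(C)C)(C(C)C)C(C)C)cc(cc1O[Si](C(C)C)(C(C)C)C(C)C)[C@H](O)CCCCCC/C=C/CCCC=C | intermediate
12 | tris-O-TIPS derivative of the target | CC(C)[Si](C(C)C)(C(C)C)Oc1cc2cc(c1)Oc1c(O[Si](C(C)C)(C(C)C)C(C)C)cc(cc1O[Si](C(C)C)(C(C)C)C(C)C)[C@H](O)CCCCCC/C=C/CCCCC2 | intermediate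
13 | target, (R)-carbinol, (E)-alkene | Oc1cc2cc(c1)Oc1c(O)cc(cc1O)[C@H](O)CCCCCC/C=C/CCCCC2 | target

## Summary

Total steps: 9. Longest linear sequence: 6 steps (1→3→4→5→11→12→13, or equally 6→8→9→10→11→12→13).

Three steps most likely to fail, each with one fallback:

1. **Step 8, macrocyclic B-alkyl Suzuki.** Risks are oligomerisation, protodeboronation and ArBr reduction at high dilution. Fallback: move the ring-closing bond to the alkene but keep the geometry controlled. Build a seco-diyne (ring A carrying a hept-5-ynyl chain, ring B carbinol carrying an oct-6-ynyl chain), close it by ring-closing alkyne metathesis with a Mo alkylidyne, then convert the cycloalkyne to the (E)-alkene by Ru-catalysed trans-hydrosilylation and protodesilylation.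

2. **Step 7, asymmetric dialkylzinc addition.** Risks are incomplete I/Zn exchange, residual ethyl transfer and ee erosion with a long functionalised chain. Fallback: add the Grignard reagent of the corresponding bromide to 10 to give the racemic alcohol, oxidise to the aryl ketone with Dess–Martin periodinane, and set (R) by (S)-CBS reduction (the aryl group acts as the large substituent).

3. **Step 4, Chan–Lam coupling of a di-ortho-substituted, electron-poor phenol.** The risk is low conversion. Fallback: metal-free O-arylation of syringaldehyde with a (3-bromo-5-methoxyphenyl)(2,4,6-trimethoxyphenyl)iodonium salt (ligand coupling at I(III), K2CO3 or t-BuOK), a method that performs well with hindered 2,6-disubstituted phenols.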